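A flat tail on a yield curve is easily taken for a stopped flask, and that is the risk in Thursday's flask, which is asked about at 15 min.

| setting | Thursday's | Monday's | flask |
|---|---|---|---|
| substrate | 0.10 M | 0.067 M | 0.10 M |
| reagent | 0.30 M | 0.30 M | 0.300 M |
| remark | the very flask that is asked about, followed so far | run made earlier |  |
| time |  |  | 15 min |

| Thursday's: time / min | Thursday's: tris adduct / % | Monday's: time / min | Monday's: tris adduct / % |
|---|---|---|---|
| 1.00 | 8.2 | 1.00 | 9.5 |
| 2.00 | 17.2 | 3.00 | 26.1 |
| 3.00 | 21.9 | 5.00 | 28.6 |
| 4.00 | 24.2 | 8.00 | 26.6 |
| 5.00 | 24.9 | 12.0 | 24.1 |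
| 6.00 | 25.0 | 15.0 | 22.6 |

(standard deviation of a reading: 0.3 percentage points)

- equivalents of reagent to substrate, everything else as given, that leave most tris adduct at 15 min
- the amount of tris adduct then, in percent of the substrate charged
- the amount of tris adduct with the amounts as given

I turned the question round and asked what would have to be true for Thursday's 25.0% at 6.00 min to stand until 15 min. My measure was the fade constant, the logarithm of the ratio of two late tris adduct readings divided by the time between them, 0.0233 min⁻¹, read from Monday's run, charged with the same [reagent]; its zero is a flask at rest, and it is pseudo-first-order if [reagent] holds level. Thursday's plateau needs that zero, yet its tris adduct, at 3 reagent each, holds 0.0750 M, a quarter of the charge, leaving 0.225 M to be accounted for before reagent could be called gone. So I carried the fade across, although Monday's run was charged with less substrate, and reckoned 20.3% at 15 min. The forecast instead said 24%, with 27.5% at 3.5 equiv, reading the plateau as “reagent running out at the stoichiometric point for tris”.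

The simulation gave 21.5%, and 24.7% at 4.82 equiv, which is more equivalents than the forecast's.

    substrate + reagent → mono adduct + by-product (k = 0.140 L mol⁻¹ s⁻¹)
    mono adduct → side product A (k = 0.0230 s⁻¹)
    reagent ⇌ dormant form (K = 0.530, k = 0.0300 s⁻¹)
    reagent + mono adduct → bis adduct + by-product (k = 0.0720 L mol⁻¹ s⁻¹)
    reagent + bis adduct → tris adduct + by-product (k = 0.160 L mol⁻¹ s⁻¹)
    reagent + tris adduct → tetra adduct + by-product (k = 0.00330 L mol⁻¹ s⁻¹)
    substrate + mono adduct → side product B (k = 0.0550 L mol⁻¹ s⁻¹)

The flask was not at rest at 15 min. My fade constant took 21.5% down to 0.925% at 150 min, but the flask held 2.23%, a fade of 0.0168 min⁻¹, slower than Monday's reading. A neighbour flask charged with 1.2 M of reagent held tris adduct and tetra adduct at 15 min that, with the two together counted as tris adduct from the start, give 0.116 min⁻¹, faster than that reading. Over the long wait in the flask itself, tetra adduct rose from 6.13% to 25.4%.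

(The data come from a simulation from invented constants.)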